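**Plan**
- Numbering (target): ring C1 (C=O), C2=C3, C4 (OMe), C5 (CH2), C6 (quaternary); side chain C8 (CHMe) and C7 (ArCHOH). Locants inside compound names follow each compound's own IUPAC numbering.
- Cuts: the C2=C3 unsaturation (made last); C6–allyl (enolate allylation); C7–C8 (aldehyde plus ring allylboronate); the C4–B and C5–B bonds (diene diboration); C6=C8 (Grignard addition and dehydration on a bought six-membered ring).
- Enabling feature: the path C8–C6–C5–C4 (side-chain methine, quaternary ring carbon, ring CH2, methoxy carbon) is a hidden 1,3-diene C8=C6–C5=C4 that the ring locks s-trans. Syn-diboration of its ring end puts an allylic boron on C5, whose γ-carbon is C8, and a second boron on C4, the latent methoxy oxygen, on the same face.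
- Forward order: the carbocycle is present from the start. The sequence is ethylidene diene, diboration, union with 3,4,5-trimethoxybenzaldehyde (alkene moves to C6=C5), C4–B to C4–OMe, ketal to enone C1(=O)–C6=C5, hydride to C5 and allyl to C6, dehydrogenation C2–C3, desilylation.
- Stereochemistry: one catalytic event (enantioselective diboration) sets C4 and C5. C5–B is relayed to C8 and C7 in the closed allylboration transition state, and C4–B becomes C4–O with retention. C6 is set by substrate control (A(1,3) strain from C8, axial attack anti to C4–OMe).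

Key step: step 5

Assumption 1: the enantiomer of the phosphonite ligand is chosen to deliver boron to the face drawn for 5.
Assumption 2: compound 1 is taken as a catalogue compound; it is otherwise one ketalisation away from cyclohexane-1,2-dione.

Step 1
Reactants: 1 1,4-dioxaspiro[4.5]decan-6-one
Product: 2 1,4-dioxaspiro[4.5]dec-7-en-6-one
Conditions: IBX (1.3 equiv), DMSO, 65 °C
Reagents that add atoms: none
Why: IBX-mediated ketone dehydrogenation; only one α-carbon carries hydrogens because the other is the ketal carbon, so a single enone can form.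

Step 2
Reactants: 2 1,4-dioxaspiro[4.5]dec-7-en-6-one
Product: 3 (±)-6-ethyl-1,4-dioxaspiro[4.5]dec-7-en-6-ol
Conditions: EtMgBr, THF, −78 to 0 °C; then H2O
Reagents that add atoms: ethylmagnesium bromide, CC[Mg]Br
Why: 1,2-Grignard addition to an enone whose carbonyl is activated and chelated by the neighbouring ketal oxygens; the new carbinol centre is racemic and is erased in step 3.

Step 3
Reactants: 3 (±)-6-ethyl-1,4-dioxaspiro[4.5]dec-7-en-6-ol
Product: 4 (6E)-6-ethylidene-1,4-dioxaspiro[4.5]dec-7-ene
Conditions: methyl N-(triethylammoniosulfonyl)carbamate (Burgess reagent), toluene, 50 °C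
Reagents that add atoms: none
Why: Burgess dehydration (syn elimination of the sulfamate); the ethyl CH2 holds the only β-hydrogens, and the transition state that turns the methyl group away from the dioxolane toward the vinylic C5–H should give the E-ethylidene diene.

Step 4
Reactants: 4 (6E)-6-ethylidene-1,4-dioxaspiro[4.5]dec-7-ene
Product: 5 (6E,7S,8S)-6-ethylidene-7,8-bis(4,4,5,5-tetramethyl-1,3,2-dioxaborolan-2-yl)-1,4-dioxaspiro[4.5]decane (boryl groups cis)
Conditions: B2pin2 (1.05 equiv), Pt(dba)3 (3 mol %), TADDOL-derived phenylphosphonite with 3,5-diisopropylphenyl groups (6 mol %, handedness selected for (7S,8S)-5), THF, 60 °C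
Reagents that add atoms: bis(pinacolato)diboron, CC1(C)OB(OC1(C)C)B1OC(C)(C)C(C)(C)O1
Why: Proposed new method: oxidative addition of the B–B bond to zerovalent platinum, binding of the less substituted ring alkene C4=C5 and syn migratory insertion put boron on the diene terminus C4 and platinum on C5 as an allyl unit (C5–C6–C8); because the ring holds the diene s-trans, the pathway that carries the second boron to the far terminus C8 (it needs an s-cis diene) is closed, so C–B reductive elimination at C5 on the same face should give the cis-1,2-bis(boronate), with the chiral phosphonite choosing the alkene face and setting C4 and C5 together; the closest known reaction types are the platinum-catalysed enantioselective 1,2-diboration of 1,3-dienes that cannot reach the s-cis form (shown on terminal vinyl groups) and the 1,4-diboration of cyclic 1,3-dienes (shown on ring alkenes).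

Step 5
Reactants: 5 (6E,7S,8S)-6-ethylidene-7,8-bis(4,4,5,5-tetramethyl-1,3,2-dioxaborolan-2-yl)-1,4-dioxaspiro[4.5]decane; 6 3,4,5-trimethoxybenzaldehyde
Product: 8 (1R,2S)-2-[(8S)-8-(4,4,5,5-tetramethyl-1,3,2-dioxaborolan-2-yl)-1,4-dioxaspiro[4.5]dec-6-en-6-yl]-1-(3,4,5-trimethoxyphenyl)propan-1-ol, via pinacol borate ester 7 (not isolated)
Conditions: 6 (1.0 equiv), toluene, 4 Å MS, 60 °C; then H2O
Reagents that add atoms: none
Why: The aldehyde oxygen binds the allylic boron on C5 and the allyl unit is transferred through a closed six-membered chair (Zimmerman–Traxler type) array B–O–C7–C8–C6–C5, so that C7–C8 forms at the γ-carbon while C5–B breaks and the double bond moves into the ring (C6=C5); hydrolysis of borate 7 on work-up frees the alcohol. The closest known reaction type is the allylboration of aldehydes with α-chiral allylic pinacol boronates made by 1,2-diboration of 1,3-dienes. No ring is closed. C8 is controlled by the C5–B stereocentre, because A(1,3) strain between the ethylidene methyl group and C5 holds the C5–B bond axial and the aldehyde can only reach the face of C8 that carries boron, which is also the face of the C4 substituent; C7 is controlled by the chair, in which the aryl group is equatorial and the methyl group, cis to the boron-bearing carbon as in a Z-crotylboronate, is axial, which should give the 7,8-syn (7R,8S) pair. Chemoselectivity between the two C–B bonds is secured because only C5–B is allylic, pinacol esters do not undergo 1,3-boron shifts, and the C4–B bond, although allylic in the product, has a fully substituted γ-carbon (C6) next to the ketal and should not compete when one equivalent of 6 is used. Thus one event joins the halves, sets two stereocentres, places the alkene where the enone is needed and keeps the latent C4 oxygen.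

Step 6
Reactants: 8 (1R,2S)-2-[(8S)-8-(4,4,5,5-tetramethyl-1,3,2-dioxaborolan-2-yl)-1,4-dioxaspiro[4.5]dec-6-en-6-yl]-1-(3,4,5-trimethoxyphenyl)propan-1-ol
Product: 9 tert-butyldimethylsilyl ether of 8
Conditions: TBSOTf, 2,6-lutidine, CH2Cl2, −78 to 0 °C
Reagents that add atoms: tert-butyldimethylsilyl triflate, CC(C)(C)[Si](C)(C)OS(=O)(=O)C(F)(F)F
Why: Silyl triflate silylation of a hindered secondary benzylic alcohol under a non-nucleophilic base leaves the ketal and the boronate untouched and masks C7–OH before a second hydroxyl is unveiled.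

Step 7
Reactants: 9 tert-butyldimethylsilyl ether of 8
Product: 10 (8S)-6-[(1R,2S)-1-(tert-butyldimethylsilyloxy)-1-(3,4,5-trimethoxyphenyl)propan-2-yl]-1,4-dioxaspiro[4.5]dec-6-en-8-ol
Conditions: H2O2 (30 % aq), NaOH, THF, 0 °C
Reagents that add atoms: hydrogen peroxide, OO
Why: Peroxide oxidation of a C–B bond proceeds by 1,2-migration of carbon from boron to oxygen with retention and without allylic shift, so C4–O lies on the face fixed in step 4.

Step 8
Reactants: 10 (8S)-6-[(1R,2S)-1-(tert-butyldimethylsilyloxy)-1-(3,4,5-trimethoxyphenyl)propan-2-yl]-1,4-dioxaspiro[4.5]dec-6-en-8-ol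
Product: 11 (8S)-6-[(1R,2S)-1-(tert-butyldimethylsilyloxy)-1-(3,4,5-trimethoxyphenyl)propan-2-yl]-8-methoxy-1,4-dioxaspiro[4.5]dec-6-ene
Conditions: NaH, MeI, THF, 0 °C to rt
Reagents that add atoms: iodomethane, CI
Why: Williamson methylation of the only free hydroxyl; no stereocentre is touched.

Step 9
Reactants: 11 (8S)-6-[(1R,2S)-1-(tert-butyldimethylsilyloxy)-1-(3,4,5-trimethoxyphenyl)propan-2-yl]-8-methoxy-1,4-dioxaspiro[4.5]dec-6-ene
Product: 12 (4S)-2-[(1R,2S)-1-(tert-butyldimethylsilyloxy)-1-(3,4,5-trimethoxyphenyl)propan-2-yl]-4-methoxycyclohex-2-en-1-one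
Conditions: aq. oxalic acid on SiO2, CH2Cl2, rt
Reagents that add atoms: water, O
Why: Mild acid hydrolysis of an α,β-unsaturated ketal, which ionises more easily than a saturated one, frees the enone C1(=O)–C6=C5 while the silyl ether and the allylic methyl ether persist.

Step 10
Reactants: 12 (4S)-2-[(1R,2S)-1-(tert-butyldimethylsilyloxy)-1-(3,4,5-trimethoxyphenyl)propan-2-yl]-4-methoxycyclohex-2-en-1-one
Product: 14 (2R,4S)-2-allyl-2-[(1R,2S)-1-(tert-butyldimethylsilyloxy)-1-(3,4,5-trimethoxyphenyl)propan-2-yl]-4-methoxycyclohexan-1-one, via lithium enolate 13 (not isolated)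
Conditions: LiBH(s-Bu)3, THF, −78 °C; then allyl bromide, HMPA, −78 °C to rt
Reagents that add atoms: allyl bromide, C=CCBr
Why: Reductive alkylation: conjugate hydride addition to the β-unsubstituted enone gives the tetrasubstituted enolate regiospecifically, and allyl bromide should then attack C6 from the face opposite the C4 methoxy group and opposite the CH(OTBS)Ar branch of C8 (whose C–H eclipses the enolate C–O to relieve A(1,3) strain), which is also the axial chair-like trajectory, so all three biases point to (6R).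

Step 11
Reactants: 14 (2R,4S)-2-allyl-2-[(1R,2S)-1-(tert-butyldimethylsilyloxy)-1-(3,4,5-trimethoxyphenyl)propan-2-yl]-4-methoxycyclohexan-1-one
Product: 17 (4R,6R)-6-allyl-6-[(1R,2S)-1-(tert-butyldimethylsilyloxy)-1-(3,4,5-trimethoxyphenyl)propan-2-yl]-4-methoxycyclohex-2-en-1-one, via lithium enolate 15 (not isolated), via sulfilimine adduct 16 (not isolated)
Conditions: LiN(i-Pr)2, THF, −78 °C; then N-tert-butylbenzenesulfinimidoyl chloride, −78 °C
Reagents that add atoms: none
Why: One-pot ketone dehydrogenation: enolisation can occur only toward C2 because C6 is quaternary, and the enolate attacks sulfur of the sulfinimidoyl chloride to give an adduct that undergoes syn elimination at low temperature, which spares the allyl group and leaves C4 and C6 untouched.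

Step 12
Reactants: 17 (4R,6R)-6-allyl-6-[(1R,2S)-1-(tert-butyldimethylsilyloxy)-1-(3,4,5-trimethoxyphenyl)propan-2-yl]-4-methoxycyclohex-2-en-1-one
Product: 18 megaphone = (4R,6R)-6-[(1R,2S)-1-hydroxy-1-(3,4,5-trimethoxyphenyl)propan-2-yl]-4-methoxy-6-(prop-2-en-1-yl)cyclohex-2-en-1-one
Conditions: HF·pyridine, THF, 0 °C
Reagents that add atoms: none
Why: Fluoride-mediated desilylation under buffered acidic conditions avoids base-induced γ-epimerisation at C4 or loss of methanol.

**Compound list**
1 | 1,4-dioxaspiro[4.5]decan-6-one | O=C1CCCCC12OCCO2 | starting material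
2 | 1,4-dioxaspiro[4.5]dec-7-en-6-one | O=C1C=CCCC12OCCO2 | intermediate
3 | (±)-6-ethyl-1,4-dioxaspiro[4.5]dec-7-en-6-ol (racemic) | CCC1(O)C=CCCC12OCCO2 | intermediate
4 | (6E)-6-ethylidene-1,4-dioxaspiro[4.5]dec-7-ene | C1COC2(O1)CCC=C/C2=C\C | intermediate
5 | (6E,7S,8S)-6-ethylidene-7,8-bis(pinacolboryl)-1,4-dioxaspiro[4.5]decane | C1COC2(O1)CC[C@H](B3OC(C)(C)C(C)(C)O3)[C@H](B3OC(C)(C)C(C)(C)O3)/C2=C\C | intermediate
6 | 3,4,5-trimethoxybenzaldehyde | COc1cc(C=O)cc(OC)c1OC | starting material
7 | pinacol borate ester of 8 (C7–O–Bpin) | C1COC2(O1)CC[C@H](B3OC(C)(C)C(C)(C)O3)C=C2[C@H](C)[C@@H](OB2OC(C)(C)C(C)(C)O2)c1cc(OC)c(OC)c(OC)c1 | intermediate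
8 | (1R,2S)-2-[(8S)-8-(pinacolboryl)-1,4-dioxaspiro[4.5]dec-6-en-6-yl]-1-(3,4,5-trimethoxyphenyl)propan-1-ol | C1COC2(O1)CC[C@H](B3OC(C)(C)C(C)(C)O3)C=C2[C@H](C)[C@@H](O)c1cc(OC)c(OC)c(OC)c1 | intermediate
9 | tert-butyldimethylsilyl ether of 8 | C1COC2(O1)CC[C@H](B3OC(C)(C)C(C)(C)O3)C=C2[C@H](C)[C@@H](O[Si](C)(C)C(C)(C)C)c1cc(OC)c(OC)c(OC)c1 | intermediate
10 | (8S)-allylic alcohol, side chain (1R,2S), O-TBS | C1COC2(O1)CC[C@H](O)C=C2[C@H](C)[C@@H](O[Si](C)(C)C(C)(C)C)c1cc(OC)c(OC)c(OC)c1 | intermediate
11 | (8S)-allylic methyl ether, side chain (1R,2S), O-TBS | C1COC2(O1)CC[C@H](OC)C=C2[C@H](C)[C@@H](O[Si](C)(C)C(C)(C)C)c1cc(OC)c(OC)c(OC)c1 | intermediate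
12 | (4S)-2-[(1R,2S)-1-(TBSO)-1-(3,4,5-trimethoxyphenyl)propan-2-yl]-4-methoxycyclohex-2-en-1-one | O=C1CC[C@H](OC)C=C1[C@H](C)[C@@H](O[Si](C)(C)C(C)(C)C)c1cc(OC)c(OC)c(OC)c1 | intermediate
13 | lithium enolate C1(O–)=C6 from conjugate reduction of 12 | [Li+].[O-]C1=C([C@H](C)[C@@H](O[Si](C)(C)C(C)(C)C)c2cc(OC)c(OC)c(OC)c2)C[C@@H](OC)CC1 | intermediate
14 | (2R,4S)-2-allyl-2-[(1R,2S)-1-(TBSO)-1-(3,4,5-trimethoxyphenyl)propan-2-yl]-4-methoxycyclohexan-1-one | C=CC[C@]1([C@H](C)[C@@H](O[Si](C)(C)C(C)(C)C)c2cc(OC)c(OC)c(OC)c2)C[C@@H](OC)CCC1=O | intermediate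
15 | lithium enolate C1(O–)=C2 of 14 | C=CC[C@]1([C@H](C)[C@@H](O[Si](C)(C)C(C)(C)C)c2cc(OC)c(OC)c(OC)c2)C[C@@H](OC)CC=C1[O-].[Li+] | intermediate
16 | C2-(N-tert-butyl-S-phenylsulfilimino) ketone (C2 and S configurations not defined) | C=CC[C@]1([C@H](C)[C@@H](O[Si](C)(C)C(C)(C)C)c2cc(OC)c(OC)c(OC)c2)C[C@@H](OC)CC(S(=NC(C)(C)C)c2ccccc2)C1=O | intermediate
17 | O-TBS-megaphone, (4R,6R), side chain (1R,2S) | C=CC[C@]1([C@H](C)[C@@H](O[Si](C)(C)C(C)(C)C)c2cc(OC)c(OC)c(OC)c2)C[C@@H](OC)C=CC1=O | intermediate
18 | megaphone, (4R,6R), side chain (1R,2S) | C=CC[C@]1([C@H](C)[C@@H](O)c2cc(OC)c(OC)c(OC)c2)C[C@@H](OC)C=CC1=O | target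

Total step count: 12. Longest linear sequence: 12 steps (1 to 18).

**Steps most likely to fail**

1. Step 4 (Proposed new method).
   - What may go wrong: delivery of the second boron to C8 (1,4-addition), slow insertion of a 1,2-disubstituted ring alkene, or weak discrimination of the alkene faces.
   - Fallback with known chemistry, setting out from 4 and returning at 11: catalytic OsO4/NMO dihydroxylation of the less hindered ring alkene, which is less deactivated by the ketal, should give the racemic cis-diol F1. Candida antarctica lipase B and vinyl acetate should acetylate the equatorial C4 hydroxyl of the unwanted enantiomer to the monoacetate F2 and leave the (7R,8S)-diol F1. MeI/Ag2O should methylate its unhindered equatorial C4 hydroxyl to the methyl ether F3. NaH and 3,4,5-trimethoxybenzyl chloride give the allyl benzyl ether F4. n-BuLi in THF at −78 °C then triggers a [2,3]-Wittig rearrangement, suprafacial from the axial C5–O bond on the C4–OMe face and syn-selective for this Z-type allyl ether, which forms C7–C8 and moves the oxygen to C7 to give the homoallylic alcohol F5. TBSOTf/2,6-lutidine gives 11.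

2. Step 10.
   - What may go wrong: sluggish C-alkylation of the crowded tetrasubstituted enolate, O-allylation or proton transfer, and erosion of facial selectivity.
   - Fallback, setting out from 12 and returning at 14: the same LiBH(s-Bu)3 conjugate reduction is quenched with allyl chloroformate to give the allyl enol carbonate F6. Zerovalent palladium (Pd2(dba)3, t-Bu-PHOX ligand of the matched hand, toluene) should convert F6 by decarboxylative Tsuji allylation into 14, the ligand reinforcing the substrate bias.

3. Step 3.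
   - What may go wrong: poor E/Z control in the elimination, or allylic transposition of the sulfamate.
   - Fallback, setting out from 2 and returning at 4: addition of 1-(trimethylsilyl)ethylmagnesium chloride to 2 gives the β-hydroxysilane F7 as two separable diastereomers. Peterson olefination is stereospecific, so KH (syn elimination) on one diastereomer and BF3·OEt2 at low temperature (anti elimination) on the other should both converge on (E)-4.

**Further compounds**
F1 | step 4 | (6E,7R,8S)-6-ethylidene-1,4-dioxaspiro[4.5]decane-7,8-diol (first formed as the racemate) | C1COC2(O1)CC[C@H](O)[C@H](O)/C2=C\C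
F2 | step 4 | (6E,7S,8R)-6-ethylidene-7-hydroxy-1,4-dioxaspiro[4.5]decan-8-yl acetate | C1COC2(O1)CC[C@@H](OC(C)=O)[C@@H](O)/C2=C\C
F3 | step 4 | (6E,7R,8S)-6-ethylidene-8-methoxy-1,4-dioxaspiro[4.5]decan-7-ol | C1COC2(O1)CC[C@H](OC)[C@H](O)/C2=C\C
F4 | step 4 | (6E,7R,8S)-6-ethylidene-8-methoxy-7-[(3,4,5-trimethoxybenzyl)oxy]-1,4-dioxaspiro[4.5]decane | C1COC2(O1)CC[C@H](OC)[C@H](OCc1cc(OC)c(OC)c(OC)c1)/C2=C\C
F5 | step 4 | (1R,2S)-2-[(8S)-8-methoxy-1,4-dioxaspiro[4.5]dec-6-en-6-yl]-1-(3,4,5-trimethoxyphenyl)propan-1-ol | C1COC2(O1)CC[C@H](OC)C=C2[C@H](C)[C@@H](O)c1cc(OC)c(OC)c(OC)c1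
F6 | step 10 | allyl (4S)-2-[(1R,2S)-1-(tert-butyldimethylsilyloxy)-1-(3,4,5-trimethoxyphenyl)propan-2-yl]-4-methoxycyclohex-1-en-1-yl carbonate | C=CCOC(=O)OC1=C([C@H](C)[C@@H](O[Si](C)(C)C(C)(C)C)c2cc(OC)c(OC)c(OC)c2)C[C@@H](OC)CC1
F7 | step 3 | 6-[1-(trimethylsilyl)ethyl]-1,4-dioxaspiro[4.5]dec-7-en-6-ol (two racemic diastereomers) | CC([Si](C)(C)C)C1(O)C=CCCC12OCCO2
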